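**Retrosynthetic overview**

- Structural feature: in ring C, C2 carries both C1' of ring B and O1, while C3 and C4 are unfunctionalised CH2 groups. C2 is therefore treated as the terminal alkene carbon of a ring-A 2-allylphenol that receives an aryl group and the phenol oxygen geminally.
- Key disconnection: C2–C1' and C2–O1 together, back to 2-allyl-5-(triisopropylsilyloxy)phenol and a ring-B arenediazonium salt. The salt carries O4' as a benzyl ether and O3' as a mesylate, because a sulfonate, unlike an ester, should not shift between neighbouring catechol oxygens once O4' is freed.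
- Ring D (the dimethylpyran on ring B) comes from an O4' 1,1-dimethylpropargyl ether by Claisen rearrangement and oxa-6π closure onto C5'. The C2' prenyl group comes from an O3' 1,1-dimethylallyl ether by Claisen rearrangement.
- Order of ring formation: rings A and B are purchased aromatics, ring C is closed in the key step, ring D afterwards; the prenyl shift and desilylation finish the route.

Key step: step 7

The route is written for the enantiomer of the pyridine–oxazoline ligand that delivers the (2S)-chroman.

**Route**

Step 1
Reactants: 1 4-bromoresorcinol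
Product: 2 2-bromo-5-(triisopropylsilyloxy)phenol
Conditions: TIPSCl (1.05 equiv), imidazole, DMF, −20 to 0 °C
Reagents that add atoms: chlorotriisopropylsilane, CC(C)[Si](Cl)(C(C)C)C(C)C
Why: Regioselective O-silylation: the bulky chlorosilane should react at the hydroxyl para to bromine, the other being shielded by the ortho bromine, so the phenol needed later as the ring-C nucleophile stays free.

Step 2
Reactants: 2 2-bromo-5-(triisopropylsilyloxy)phenol, 3 allyltributylstannane
Product: 4 2-allyl-5-(triisopropylsilyloxy)phenol
Conditions: Pd(PPh3)4 (5 mol %), PhMe, 100 °C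
Reagents that add atoms: none
Why: Migita–Kosugi–Stille cross-coupling of the aryl bromide with the allylstannane runs under neutral, fluoride-free conditions that leave the free phenol and the aryl silyl ether untouched and place the allyl group on the future C4a.

Step 3
Reactants: 5 4-nitrocatechol
Product: 6 2-(benzyloxy)-5-nitrophenol
Conditions: BnBr (1.05 equiv), NaHCO3, NaI (cat.), DMF, 40 °C
Reagents that add atoms: benzyl bromide, BrCc1ccccc1
Why: Williamson etherification under weak base: only the more acidic hydroxyl para to the nitro group is deprotonated by hydrogencarbonate, so benzylation should occur at the oxygen that becomes O4'.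

Step 4
Reactants: 6 2-(benzyloxy)-5-nitrophenol
Product: 7 2-(benzyloxy)-5-nitrophenyl methanesulfonate
Conditions: MsCl, Et3N, CH2Cl2, 0 °C
Reagents that add atoms: methanesulfonyl chloride, CS(=O)(=O)Cl
Why: Sulfonylation of the remaining phenol gives a mesylate that tolerates acid, hydrogenation and heat and, lacking a feasible five-membered transition state for sulfonyl transfer, should stay on O3' when O4' is later freed.

Step 5
Reactants: 7 2-(benzyloxy)-5-nitrophenyl methanesulfonate
Product: 8 5-amino-2-(benzyloxy)phenyl methanesulfonate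
Conditions: H2 (1 atm), Pt/C (sulfided), EtOAc, rt
Reagents that add atoms: none
Why: Chemoselective catalytic hydrogenation of the nitro group: sulfided platinum on carbon reduces nitroarenes to anilines without hydrogenolysis of benzyl ethers or aryl sulfonates.

Step 6
Reactants: 8 5-amino-2-(benzyloxy)phenyl methanesulfonate
Product: 9 4-(benzyloxy)-3-(methanesulfonyloxy)benzenediazonium tetrafluoroborate
Conditions: t-BuONO, HBF4 (48 % aq.), EtOH, 0 °C; precipitation with Et2O
Reagents that add atoms: tert-butyl nitrite, CC(C)(C)ON=O; tetrafluoroboric acid, [H+].F[B-](F)(F)F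
Why: Diazotisation of the aniline by the alkyl nitrite in the presence of tetrafluoroboric acid gives the isolable arenediazonium salt needed for Heck–Matsuda chemistry, the ether and sulfonate being stable to cold acid.

Step 7
Reactants: 4 2-allyl-5-(triisopropylsilyloxy)phenol, 9 4-(benzyloxy)-3-(methanesulfonyloxy)benzenediazonium tetrafluoroborate
Product: 10 (2S)-2-[4-(benzyloxy)-3-(methanesulfonyloxy)phenyl]-7-(triisopropylsilyloxy)chroman
Conditions: Pd2(dba)3 (4 mol %), 4-tert-butyl-2-[5-(trifluoromethyl)pyridin-2-yl]-4,5-dihydrooxazole (10 mol %; the enantiomer that gives the (2S)-chroman), 2,6-di-tert-butyl-4-methylpyridine (1.1 equiv), DMA, 0 °C to rt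
Reagents that add atoms: none
Why: Proposed new method: oxidative addition of 9 to zerovalent palladium gives a cationic arylpalladium complex that inserts the terminal alkene of 4 with aryl transfer to the CH2 terminus, β-hydride elimination and re-insertion of the retained hydride then walk palladium onto that same, now benzylic, carbon as a cationic η3-benzyl complex, and the phenol oxygen attacks it, releasing zerovalent palladium for the next diazonium ion and a proton that the hindered pyridine takes up. The closest known reaction types are palladium-catalysed enantioselective 1,1-difunctionalisations of terminal alkenes through π-benzyl intermediates (1,1-diarylation, 1,1-arylfluorination) and Heck–Matsuda arylations of allylphenols; geminal aryl-oxygenation by a tethered phenol has not been shown. Ring C is closed by 6-exo-tet attack of O1 on the palladium-bound benzylic carbon, so that C2–C1' and C2–O1 arise in one operation. The C2 stereocentre is controlled by the chiral pyridine–oxazoline ligand, which selects the alkene face on which palladium binds and travels and thereby the face of the η3-benzyl complex that oxygen opens from the side opposite to the metal. The step needs geminal over vicinal addition and over loss of the cinnamyl Heck alkene, ring-B over ring-A benzylic palladium, and C–C coupling over azo coupling: the para-benzyloxy group of ring B stabilises the η3-benzyl cation, only that carbon lets the phenol close a six-membered ring (palladium at the ring-A benzylic carbon has no productive exit and should walk back), and the absence of phenoxide together with the bulky silyl ether next to the activated ring-A positions disfavours azo coupling. The hindered pyridine removes HBF4, which would otherwise cleave the silyl ether or ionise the product at C2.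

Step 8
Reactants: 10 (2S)-2-[4-(benzyloxy)-3-(methanesulfonyloxy)phenyl]-7-(triisopropylsilyloxy)chroman
Product: 11 (2S)-2-[4-hydroxy-3-(methanesulfonyloxy)phenyl]-7-(triisopropylsilyloxy)chroman
Conditions: H2 (1 atm), Pd/C (10 wt %), EtOAc, rt
Reagents that add atoms: none
Why: Catalytic hydrogenolysis of the O-benzyl ether under neutral conditions at atmospheric pressure frees O4'; the cyclic benzylic C2–O1 bond of flavans is normally retained under such conditions, and the mesylate and silyl ether are inert.

Step 9
Reactants: 11 (2S)-2-[4-hydroxy-3-(methanesulfonyloxy)phenyl]-7-(triisopropylsilyloxy)chroman, 12 3-chloro-3-methylbut-1-yne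
Product: 13 (2S)-2-[3-(methanesulfonyloxy)-4-(2-methylbut-3-yn-2-yloxy)phenyl]-7-(triisopropylsilyloxy)chroman
Conditions: DBU, CuCl2·2H2O (1 mol %), MeCN, 0 °C
Reagents that add atoms: none
Why: Copper-catalysed O-propargylation of the phenol with the tertiary propargylic chloride (through a copper allenylidene) forms the hindered aryl ether at 0 °C, where the electron-withdrawing ortho mesylate and the low temperature should keep the para-phenoxide from opening ring C through a quinone methide.

Step 10
Reactants: 13 (2S)-2-[3-(methanesulfonyloxy)-4-(2-methylbut-3-yn-2-yloxy)phenyl]-7-(triisopropylsilyloxy)chroman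
Product: 15 2,2-dimethyl-6-[(2S)-7-(triisopropylsilyloxy)chroman-2-yl]-2H-chromen-8-yl methanesulfonate, via allenylphenol 14 (not isolated)
Conditions: o-xylene, 140 °C
Reagents that add atoms: none
Why: Aryl propargyl ether Claisen rearrangement to C5' (the other ortho carbon, C3', is blocked by the mesylate), enolisation to allenylphenol 14, 1,5-hydrogen shift and oxa-6π electrocyclisation should close the 2,2-dimethyl-2H-pyran ring D under neutral thermal conditions that do not touch C2.

Step 11
Reactants: 15 2,2-dimethyl-6-[(2S)-7-(triisopropylsilyloxy)chroman-2-yl]-2H-chromen-8-yl methanesulfonate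
Product: 16 2,2-dimethyl-6-[(2S)-7-(triisopropylsilyloxy)chroman-2-yl]-2H-chromen-8-ol
Conditions: LDA (3 equiv), THF, −78 to 0 °C; then aq. NH4Cl
Reagents that add atoms: none
Why: Base-induced E1cB cleavage of the aryl mesylate: the hindered amide deprotonates the S-methyl group and the phenoxide leaves with formation of sulfene (trapped by excess amide), while silyl ether, chromene and benzylic ether are inert to this non-nucleophilic base at low temperature.

Step 12
Reactants: 16 2,2-dimethyl-6-[(2S)-7-(triisopropylsilyloxy)chroman-2-yl]-2H-chromen-8-ol, 12 3-chloro-3-methylbut-1-yne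
Product: 17 (2S)-2-[2,2-dimethyl-8-(2-methylbut-3-yn-2-yloxy)-2H-chromen-6-yl]-7-(triisopropylsilyloxy)chroman
Conditions: DBU, CuCl2·2H2O (1 mol %), MeCN, 0 °C
Reagents that add atoms: none
Why: Copper-catalysed O-propargylation as in step 9, now at the only free phenol, O3', which is meta to C1' and so cannot trigger ring opening.

Step 13
Reactants: 17 (2S)-2-[2,2-dimethyl-8-(2-methylbut-3-yn-2-yloxy)-2H-chromen-6-yl]-7-(triisopropylsilyloxy)chroman
Product: 18 (2S)-2-[2,2-dimethyl-8-(2-methylbut-3-en-2-yloxy)-2H-chromen-6-yl]-7-(triisopropylsilyloxy)chroman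
Conditions: H2 (1 atm), Pd/CaCO3 poisoned with Pb(OAc)2 (Lindlar catalyst), quinoline, EtOAc, rt
Reagents that add atoms: none
Why: Lindlar semi-hydrogenation stops at the terminal alkene and leaves the disubstituted chromene double bond intact, giving the 1,1-dimethylallyl ether.

Step 14
Reactants: 18 (2S)-2-[2,2-dimethyl-8-(2-methylbut-3-en-2-yloxy)-2H-chromen-6-yl]-7-(triisopropylsilyloxy)chroman
Product: 20 2,2-dimethyl-7-(3-methylbut-2-enyl)-6-[(2S)-7-(triisopropylsilyloxy)chroman-2-yl]-2H-chromen-8-ol, via cyclohexadienone 19 (not isolated)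
Conditions: PhMe, 110 °C, sealed tube
Reagents that add atoms: none
Why: Aromatic Claisen rearrangement: the [3,3] shift delivers the CH2 terminus of the allyl unit to C7 of the chromene (C2' of ring B), the only ortho carbon carrying hydrogen, and tautomerisation of dienone 19 gives the ortho-prenylphenol.

Step 15
Reactants: 20 2,2-dimethyl-7-(3-methylbut-2-enyl)-6-[(2S)-7-(triisopropylsilyloxy)chroman-2-yl]-2H-chromen-8-ol
Product: 21 kazinol B, (2S)-2-[8-hydroxy-2,2-dimethyl-7-(3-methylbut-2-enyl)-2H-chromen-6-yl]chroman-7-ol
Conditions: TBAF, AcOH, THF, 0 °C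
Reagents that add atoms: none
Why: Fluoride-mediated cleavage of the aryl silyl ether, buffered with acetic acid, liberates the 7-hydroxyl without affecting the chromene, the prenyl group or the C2 stereocentre.

**Compound list**

1 | 4-bromoresorcinol | Oc1ccc(Br)c(O)c1 | starting material
2 | 2-bromo-5-(triisopropylsilyloxy)phenol | Oc1cc(O[Si](C(C)C)(C(C)C)C(C)C)ccc1Br | intermediate
3 | allyltributylstannane | C=CC[Sn](CCCC)(CCCC)CCCC | starting material
4 | 2-allyl-5-(triisopropylsilyloxy)phenol | C=CCc1ccc(O[Si](C(C)C)(C(C)C)C(C)C)cc1O | intermediate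
5 | 4-nitrocatechol | Oc1ccc([N+](=O)[O-])cc1O | starting material
6 | 2-(benzyloxy)-5-nitrophenol | O=[N+]([O-])c1ccc(OCc2ccccc2)c(O)c1 | intermediate
7 | 2-(benzyloxy)-5-nitrophenyl methanesulfonate | CS(=O)(=O)Oc1cc([N+](=O)[O-])ccc1OCc1ccccc1 | intermediate
8 | 5-amino-2-(benzyloxy)phenyl methanesulfonate | CS(=O)(=O)Oc1cc(N)ccc1OCc1ccccc1 | intermediate
9 | 4-(benzyloxy)-3-(methanesulfonyloxy)benzenediazonium tetrafluoroborate | CS(=O)(=O)Oc1cc([N+]#N)ccc1OCc1ccccc1.F[B-](F)(F)F | intermediate
10 | (2S)-2-[4-(benzyloxy)-3-(methanesulfonyloxy)phenyl]-7-(triisopropylsilyloxy)chroman | CS(=O)(=O)Oc1cc([C@@H]2CCc3ccc(O[Si](C(C)C)(C(C)C)C(C)C)cc3O2)ccc1OCc1ccccc1 | intermediate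
11 | (2S)-2-[4-hydroxy-3-(methanesulfonyloxy)phenyl]-7-(triisopropylsilyloxy)chroman | CS(=O)(=O)Oc1cc([C@@H]2CCc3ccc(O[Si](C(C)C)(C(C)C)C(C)C)cc3O2)ccc1O | intermediate
12 | 3-chloro-3-methylbut-1-yne | CC(C)(Cl)C#C | starting material
13 | (2S)-2-[3-(methanesulfonyloxy)-4-(2-methylbut-3-yn-2-yloxy)phenyl]-7-(triisopropylsilyloxy)chroman | CS(=O)(=O)Oc1cc([C@@H]2CCc3ccc(O[Si](C(C)C)(C(C)C)C(C)C)cc3O2)ccc1OC(C)(C)C#C | intermediate
14 | (2S)-2-[4-hydroxy-3-(methanesulfonyloxy)-5-(3-methylbuta-1,2-dienyl)phenyl]-7-(triisopropylsilyloxy)chroman (allenylphenol, not isolated) | CS(=O)(=O)Oc1cc([C@@H]2CCc3ccc(O[Si](C(C)C)(C(C)C)C(C)C)cc3O2)cc(C=C=C(C)C)c1O | intermediate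
15 | 2,2-dimethyl-6-[(2S)-7-(triisopropylsilyloxy)chroman-2-yl]-2H-chromen-8-yl methanesulfonate | CS(=O)(=O)Oc1cc([C@@H]2CCc3ccc(O[Si](C(C)C)(C(C)C)C(C)C)cc3O2)cc2c1OC(C)(C)C=C2 | intermediate
16 | 2,2-dimethyl-6-[(2S)-7-(triisopropylsilyloxy)chroman-2-yl]-2H-chromen-8-ol | Oc1cc([C@@H]2CCc3ccc(O[Si](C(C)C)(C(C)C)C(C)C)cc3O2)cc2c1OC(C)(C)C=C2 | intermediate
17 | (2S)-2-[2,2-dimethyl-8-(2-methylbut-3-yn-2-yloxy)-2H-chromen-6-yl]-7-(triisopropylsilyloxy)chroman | C#CC(C)(C)Oc1cc([C@@H]2CCc3ccc(O[Si](C(C)C)(C(C)C)C(C)C)cc3O2)cc2c1OC(C)(C)C=C2 | intermediate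
18 | (2S)-2-[2,2-dimethyl-8-(2-methylbut-3-en-2-yloxy)-2H-chromen-6-yl]-7-(triisopropylsilyloxy)chroman | C=CC(C)(C)Oc1cc([C@@H]2CCc3ccc(O[Si](C(C)C)(C(C)C)C(C)C)cc3O2)cc2c1OC(C)(C)C=C2 | intermediate
19 | 2,2-dimethyl-7-(3-methylbut-2-enyl)-6-[(2S)-7-(triisopropylsilyloxy)chroman-2-yl]-2H-chromen-8(7H)-one (cyclohexadienone, both epimers at the sp3 ring carbon, not isolated) | CC(C)=CCC1C(=O)C2=C(C=CC(C)(C)O2)C=C1[C@@H]1CCc2ccc(O[Si](C(C)C)(C(C)C)C(C)C)cc2O1 | intermediate
20 | 2,2-dimethyl-7-(3-methylbut-2-enyl)-6-[(2S)-7-(triisopropylsilyloxy)chroman-2-yl]-2H-chromen-8-ol | CC(C)=CCc1c([C@@H]2CCc3ccc(O[Si](C(C)C)(C(C)C)C(C)C)cc3O2)cc2c(c1O)OC(C)(C)C=C2 | intermediate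
21 | kazinol B, (2S)-2-[8-hydroxy-2,2-dimethyl-7-(3-methylbut-2-enyl)-2H-chromen-6-yl]chroman-7-ol | CC(C)=CCc1c([C@@H]2CCc3ccc(O)cc3O2)cc2c(c1O)OC(C)(C)C=C2 | target

**Step count**

Total: 15 steps. Longest linear sequence: 13 steps (steps 3 to 15, from 4-nitrocatechol).

**Steps most likely to fail**

Step 7 (proposed new method). What may go wrong:
- the cinnamyl Heck alkene is released before the chain walk is complete;
- palladium drains through the ring-A benzylic position;
- azo coupling takes place on ring A;
- the ligand exerts too little facial control.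

The fallback uses known chemistry only, sets out from 9 and returns at 10:
- Sandmeyer-type borylation of 9 with tetrahydroxydiboron in MeOH should give [4-(benzyloxy)-3-(methanesulfonyloxy)phenyl]boronic acid F1.
- Commercial 7-hydroxy-4H-chromen-4-one is silylated (TIPSCl, imidazole) to 7-(triisopropylsilyloxy)-4H-chromen-4-one F2.
- Asymmetric conjugate addition of F1 to F2, catalysed by divalent palladium (Pd(OCOCF3)2, the tert-butyl pyridine–oxazoline antipode that furnishes the 2S product, aqueous ClCH2CH2Cl, 60 °C), forms C2–C1' on a preformed ring C and should give (2S)-2-[4-(benzyloxy)-3-(methanesulfonyloxy)phenyl]-7-(triisopropylsilyloxy)chroman-4-one F3.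
- NaBH4 reduction gives (2S)-2-[4-(benzyloxy)-3-(methanesulfonyloxy)phenyl]-7-(triisopropylsilyloxy)chroman-4-ol F4.
- Ionic hydrogenation of the doubly oxygen-activated C4 alcohol (Et3SiH, CF3CO2H, CH2Cl2, −20 °C) gives 10.

Step 11. What may go wrong: sulfene elimination is sluggish on the crowded, electron-rich ring, or the amide base attacks the silyl ether, so the two oxygen protecting groups are not differentiated cleanly. The fallback sets out from 15 and returns at 16. Both groups are removed together with KOH in MeOH/THF at 50 °C to give 2,2-dimethyl-6-[(2S)-7-hydroxychroman-2-yl]-2H-chromen-8-ol F5. TIPSCl/imidazole at low temperature should then silylate the unhindered ring-A 7-hydroxyl in preference to the chromene 8-hydroxyl, which is flanked by and hydrogen-bonded to the pyran oxygen, giving 16.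

Step 14. What may go wrong: the tertiary allyl ether ionises (loss of isoprene or a 1,3-shift) faster than the [3,3] shift into the crowded C7 position, or the product prenylphenol cyclises thermally onto its neighbouring hydroxyl. The fallback sets out from 16 and returns at 20, bypassing 17 to 19. The sodium phenoxide of 16 (NaH, PhMe) is C-alkylated with 1-bromo-3-methylbut-2-ene at 0 °C to rt; in the non-polar solvent the tight ion pair directs alkylation to the ortho carbon, and C7 is the only free one. This fallback makes no compound outside the list (F0).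

**Further compounds**

F1 | step 7 | [4-(benzyloxy)-3-(methanesulfonyloxy)phenyl]boronic acid | CS(=O)(=O)Oc1cc(B(O)O)ccc1OCc1ccccc1
F2 | step 7 | 7-(triisopropylsilyloxy)-4H-chromen-4-one | O=c1ccoc2cc(O[Si](C(C)C)(C(C)C)C(C)C)ccc12
F3 | step 7 | (2S)-2-[4-(benzyloxy)-3-(methanesulfonyloxy)phenyl]-7-(triisopropylsilyloxy)chroman-4-one | CS(=O)(=O)Oc1cc([C@@H]2CC(=O)c3ccc(O[Si](C(C)C)(C(C)C)C(C)C)cc3O2)ccc1OCc1ccccc1
F4 | step 7 | (2S)-2-[4-(benzyloxy)-3-(methanesulfonyloxy)phenyl]-7-(triisopropylsilyloxy)chroman-4-ol (C4 epimers, 2,4-cis expected to predominate) | CS(=O)(=O)Oc1cc([C@@H]2CC(O)c3ccc(O[Si](C(C)C)(C(C)C)C(C)C)cc3O2)ccc1OCc1ccccc1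
F5 | step 11 | 2,2-dimethyl-6-[(2S)-7-hydroxychroman-2-yl]-2H-chromen-8-ol | Oc1cc([C@@H]2CCc3ccc(O)cc3O2)cc2c1OC(C)(C)C=C2
F0 | step 14 | none | none
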